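**Plan** (prostanoid numbering: C1 = CO2H, C8 and C12 = ring CH, C9 = ring C=O, C10=C11 = ring alkene, C13=C14 = side-chain alkene, C15 = CHOAc)

1. Retrosynthetic cuts, in order: the C15 O–acetyl and O–silyl bonds; the ring bond C9–C10; the C8–C12 bond (with C14–O as its pericyclic partner); the ester C–O bond; the C13–C14 bond.
2. Enabling feature: in the cyclopent-2-enone (C8–C9–C10–C11–C12), C10 and C11 carry only hydrogen and C9 is a ketone. The ring is therefore an isomer of the open 4-alkynal OHC(9)–C8–C12–C11≡C10H, and moving the aldehyde hydrogen to C11 while C9 bonds to C10 closes it without base, oxidant or reductant.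
3. Forward: the chain is built first. An α-silyloxy aldehyde (C14–C20) and a C4 diyne (C10–C13) give an E-enynol; its azelate ester (C1–C9) undergoes an Ireland–Claisen rearrangement that joins C8 to C12; C9 is adjusted to CHO and the alkyne freed; the ring is the last C–C bond; desilylation and acetylation finish.
4. Stereochemistry: C15 comes from (S)-oct-1-en-3-ol; a temporary C14 carbinol is set by Felkin–Anh addition; C12, C8 and the 13E alkene arise by chirality transfer through the chair Ireland–Claisen transition state; the ring closure creates no stereocentre.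
5. Helpers, all removed by step 11: the C14 oxygen (consumed in the rearrangement), the SiMe3 cap on the alkyne, the silyl ether at C15 and the methyl ester at C1.

Key step: step 10

Assumption: (S)-oct-1-en-3-ol is bought as the single enantiomer (it is also accessible by lipase resolution of the racemate).

**Step 1**
Reactants: 1 (S)-oct-1-en-3-ol
Product: 2 tert-butyl(dimethyl){[(3S)-oct-1-en-3-yl]oxy}silane
Conditions: t-BuMe2SiCl, imidazole, DMF, rt
Reagents that add atoms: tert-butyldimethylsilyl chloride, CC(C)(C)[Si](C)(C)Cl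
Why: Imidazole-promoted silylation of a secondary alcohol is routine and does not touch the stereocentre that becomes C15.

**Step 2**
Reactants: 2 tert-butyl(dimethyl){[(3S)-oct-1-en-3-yl]oxy}silane
Product: 4 (2S)-2-{[tert-butyl(dimethyl)silyl]oxy}heptanal, via secondary ozonide 3 (not isolated)
Conditions: O3, CH2Cl2, −78 °C; then PPh3, −78 °C to rt
Reagents that add atoms: ozone, [O-][O+]=O
Why: Ozonolysis with reductive work-up cleaves the only alkene to the α-silyloxy aldehyde (C14 aldehyde), which should keep its configuration if used crude; no new stereocentre.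

**Step 3**
Reactants: 4 (2S)-2-{[tert-butyl(dimethyl)silyl]oxy}heptanal; 5 1,4-bis(trimethylsilyl)buta-1,3-diyne
Product: 6 (5R,6S)-6-{[tert-butyl(dimethyl)silyl]oxy}-1-(trimethylsilyl)undeca-1,3-diyn-5-ol
Conditions: 5, MeLi·LiBr, THF, −78 °C to rt; then 4, −78 °C; aq. NH4Cl
Reagents that add atoms: none
Why: Mono-desilylation of 5 gives the lithium diynide, whose addition to the non-chelating α-silyloxy aldehyde should follow the Felkin–Anh model (silyloxy group anti to the nucleophile) and favour the anti 5R carbinol; the syn epimer is removed by chromatography.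

**Step 4**
Reactants: 6 (5R,6S)-6-{[tert-butyl(dimethyl)silyl]oxy}-1-(trimethylsilyl)undeca-1,3-diyn-5-ol
Product: 7 (3E,5R,6S)-6-{[tert-butyl(dimethyl)silyl]oxy}-1-(trimethylsilyl)undec-3-en-1-yn-5-ol
Conditions: NaAlH2(OCH2CH2OMe)2 (Red-Al), THF, 0 °C; aq. potassium sodium tartrate
Reagents that add atoms: none
Why: Alkoxide-directed trans-hydroalumination of the triple bond next to the carbinol (the standard reduction of 2,4-diyn-1-ols to E-2-en-4-yn-1-ols) should give the E-alkene and leave the silyl-capped alkyne alone.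

**Step 5**
Reactants: 7 (3E,5R,6S)-6-{[tert-butyl(dimethyl)silyl]oxy}-1-(trimethylsilyl)undec-3-en-1-yn-5-ol; 8 9-methoxy-9-oxononanoic acid (monomethyl azelate)
Product: 9 1-[(3E,5R,6S)-6-{[tert-butyl(dimethyl)silyl]oxy}-1-(trimethylsilyl)undec-3-en-1-yn-5-yl] 9-methyl nonanedioate
Conditions: EDC·HCl, DMAP, CH2Cl2, rt
Reagents that add atoms: none
Why: Carbodiimide (Steglich) esterification of a secondary allylic alcohol attaches the complete C1–C9 chain through the C14 oxygen without disturbing either stereocentre.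

**Step 6**
Reactants: 9 1-[(3E,5R,6S)-6-{[tert-butyl(dimethyl)silyl]oxy}-1-(trimethylsilyl)undec-3-en-1-yn-5-yl] 9-methyl nonanedioate
Product: 12 (2R)-2-[(3R,4E,6S)-6-{[tert-butyl(dimethyl)silyl]oxy}-1-(trimethylsilyl)undec-4-en-1-yn-3-yl]-9-methoxy-9-oxononanoic acid, via bis(silyl ketene acetal) 10 (not isolated), via rearranged trimethylsilyl ester 11 (not isolated)
Conditions: LiN(i-Pr)2 (2.4 equiv), THF, −78 °C; Me3SiCl, Et3N, −78 °C to 50 °C; 1 M HCl work-up
Reagents that add atoms: none
Why: Ireland–Claisen rearrangement: kinetic enolization in THF places the C7 chain cis to the allylic oxygen, and the chair transition state with the C15-bearing substituent equatorial transfers the C14 configuration to C12, sets C8 anti to it and gives the 13E alkene; the methyl ester is also O-silylated but cannot rearrange and should return on acidic work-up.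

**Step 7**
Reactants: 12 (2R)-2-[(3R,4E,6S)-6-{[tert-butyl(dimethyl)silyl]oxy}-1-(trimethylsilyl)undec-4-en-1-yn-3-yl]-9-methoxy-9-oxononanoic acid
Product: 15 methyl (8R,9R,10E,12S)-12-{[tert-butyl(dimethyl)silyl]oxy}-8-(hydroxymethyl)-9-[(trimethylsilyl)ethynyl]heptadec-10-enoate, via mixed carbonic anhydride 13 (not isolated), via aldehyde 14 (not isolated)
Conditions: i-BuOCOCl, N-methylmorpholine, THF, −15 °C; then NaBH4, H2O, 0 °C
Reagents that add atoms: none
Why: Borohydride reduction of the mixed carbonic anhydride should reduce only the C9 carboxyl and spare the methyl ester, alkene and alkyne; no stereocentre is affected.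

**Step 8**
Reactants: 15 methyl (8R,9R,10E,12S)-12-{[tert-butyl(dimethyl)silyl]oxy}-8-(hydroxymethyl)-9-[(trimethylsilyl)ethynyl]heptadec-10-enoate
Product: 16 (8R,9R,10E,12S)-12-{[tert-butyl(dimethyl)silyl]oxy}-9-ethynyl-8-(hydroxymethyl)heptadec-10-enoic acid
Conditions: LiOH, THF/MeOH/H2O, rt; then 1 M HCl to pH 4
Reagents that add atoms: lithium hydroxide, [Li+].[OH-]
Why: Saponification of the methyl ester and hydroxide-induced cleavage of the alkynyl C–Si bond should occur in one operation at a stage with no base-sensitive centre, while the secondary silyl ether survives.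

**Step 9**
Reactants: 16 (8R,9R,10E,12S)-12-{[tert-butyl(dimethyl)silyl]oxy}-9-ethynyl-8-(hydroxymethyl)heptadec-10-enoic acid
Product: 17 (8R,9R,10E,12S)-12-{[tert-butyl(dimethyl)silyl]oxy}-9-ethynyl-8-formylheptadec-10-enoic acid
Conditions: Dess–Martin periodinane, CH2Cl2, 0 °C to rt
Reagents that add atoms: none
Why: Dess–Martin oxidation takes the primary alcohol to the aldehyde under near-neutral conditions that should not epimerize C8; the aldehyde is used directly.

**Step 10**
Reactants: 17 (8R,9R,10E,12S)-12-{[tert-butyl(dimethyl)silyl]oxy}-9-ethynyl-8-formylheptadec-10-enoic acid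
Product: 18 7-[(1R,2S)-2-[(1E,3S)-3-{[tert-butyl(dimethyl)silyl]oxy}oct-1-en-1-yl]-5-oxocyclopent-3-en-1-yl]heptanoic acid
Conditions: [Rh(Ph2PCH2CH2PPh2)]2(BF4)2 (5 mol %), degassed acetone, 25 °C
Reagents that add atoms: none
Why: Oxidative addition of the aldehyde C–H bond to the cationic monovalent rhodium centre gives an acyl hydride of trivalent rhodium to which the tethered terminal alkyne binds; net trans addition of Rh–H across C10≡C11 puts hydrogen on C11 and rhodium on C10 in a six-membered acyl(alkenyl)rhodacycle, and C–C reductive elimination forms the C9–C10 bond. The closest known reaction type is the rhodium-catalysed intramolecular trans-hydroacylation of 4-alkynals to cyclopent-2-enones. The five-membered ring (C8–C9–C10–C11–C12) is closed in a formally 5-endo-dig mode with respect to the alkyne, made possible by the metallacycle. No stereocentre is created; C8 and C12 come from step 6, the neutral base-free conditions should leave the α-aldehyde centre C8 untouched, and the trans arrangement is also the more stable one in the ring. The step needs selectivity for the alkyne over the C13=C14 alkene (a 4-alkenal unit that could give a cyclopentanone) and for endo over exo acyl transfer (which would give a 2-methylenecyclobutanone); the unhindered terminal alkyne should bind far better than a 1,2-disubstituted alkene flanked by C12 and the silyloxy-bearing C15, and the four-membered alternative is strained. The 4-substituted cyclopentenone, prone to base-induced double-bond migration, is thus formed as the last C–C bond by a reagent-free isomerization.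

**Step 11**
Reactants: 18 7-[(1R,2S)-2-[(1E,3S)-3-{[tert-butyl(dimethyl)silyl]oxy}oct-1-en-1-yl]-5-oxocyclopent-3-en-1-yl]heptanoic acid
Product: 19 7-[(1R,2S)-2-[(1E,3S)-3-hydroxyoct-1-en-1-yl]-5-oxocyclopent-3-en-1-yl]heptanoic acid (PGA1)
Conditions: HF·pyridine, THF, 0 °C
Reagents that add atoms: none
Why: Acidic fluoride desilylation should free the C15 alcohol without the basic conditions that isomerize the enone.

**Step 12**
Reactants: 19 7-[(1R,2S)-2-[(1E,3S)-3-hydroxyoct-1-en-1-yl]-5-oxocyclopent-3-en-1-yl]heptanoic acid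
Product: 21 7-[(1R,2S)-2-[(1E,3S)-3-acetoxyoct-1-en-1-yl]-5-oxocyclopent-3-en-1-yl]heptanoic acid (CNP0281518.1), via mixed acetic anhydride 20 (not isolated)
Conditions: Ac2O, pyridine, rt; then H2O
Reagents that add atoms: acetic anhydride, CC(=O)OC(C)=O; water, O
Why: Pyridine-mediated acetylation of the allylic alcohol is standard for this ring system; the carboxyl group is transiently acetylated and should be released by hydrolysis of the mixed anhydride on aqueous work-up.

**Compound list**

1 | (S)-oct-1-en-3-ol | CCCCC[C@H](O)C=C | starting material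
2 | tert-butyl(dimethyl){[(3S)-oct-1-en-3-yl]oxy}silane | CCCCC[C@H](O[Si](C)(C)C(C)(C)C)C=C | intermediate
3 | tert-butyl(dimethyl){[(1S)-1-(1,2,4-trioxolan-3-yl)hexyl]oxy}silane (epimers at the ring carbon; not isolated) | CCCCC[C@H](O[Si](C)(C)C(C)(C)C)C1OCOO1 | intermediate
4 | (2S)-2-{[tert-butyl(dimethyl)silyl]oxy}heptanal | CCCCC[C@H](O[Si](C)(C)C(C)(C)C)C=O | intermediate
5 | 1,4-bis(trimethylsilyl)buta-1,3-diyne | C[Si](C)(C)C#CC#C[Si](C)(C)C | starting material
6 | (5R,6S)-6-{[tert-butyl(dimethyl)silyl]oxy}-1-(trimethylsilyl)undeca-1,3-diyn-5-ol | CCCCC[C@H](O[Si](C)(C)C(C)(C)C)[C@H](O)C#CC#C[Si](C)(C)C | intermediate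
7 | (3E,5R,6S)-6-{[tert-butyl(dimethyl)silyl]oxy}-1-(trimethylsilyl)undec-3-en-1-yn-5-ol | CCCCC[C@H](O[Si](C)(C)C(C)(C)C)[C@H](O)/C=C/C#C[Si](C)(C)C | intermediate
8 | 9-methoxy-9-oxononanoic acid (monomethyl azelate) | COC(=O)CCCCCCCC(=O)O | starting material
9 | 1-[(3E,5R,6S)-6-{[tert-butyl(dimethyl)silyl]oxy}-1-(trimethylsilyl)undec-3-en-1-yn-5-yl] 9-methyl nonanedioate | CCCCC[C@H](O[Si](C)(C)C(C)(C)C)[C@H](OC(=O)CCCCCCCC(=O)OC)/C=C/C#C[Si](C)(C)C | intermediate
10 | bis(trimethylsilyl ketene acetal) of 9 (C7 chain cis to the allylic oxygen; not isolated) | CCCCC[C@H](O[Si](C)(C)C(C)(C)C)[C@H](O/C(O[Si](C)(C)C)=C\CCCCC/C=C(\OC)O[Si](C)(C)C)/C=C/C#C[Si](C)(C)C | intermediate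
11 | trimethylsilyl ester of 12 still carrying the methyl trimethylsilyl ketene acetal at the chain end (not isolated) | CCCCC[C@@H](/C=C/[C@@H](C#C[Si](C)(C)C)[C@@H](CCCCC/C=C(\OC)O[Si](C)(C)C)C(=O)O[Si](C)(C)C)O[Si](C)(C)C(C)(C)C | intermediate
12 | (2R)-2-[(3R,4E,6S)-6-{[tert-butyl(dimethyl)silyl]oxy}-1-(trimethylsilyl)undec-4-en-1-yn-3-yl]-9-methoxy-9-oxononanoic acid | CCCCC[C@@H](/C=C/[C@@H](C#C[Si](C)(C)C)[C@@H](CCCCCCC(=O)OC)C(=O)O)O[Si](C)(C)C(C)(C)C | intermediate
13 | isobutyl carbonic mixed anhydride of 12 (not isolated) | CCCCC[C@@H](/C=C/[C@@H](C#C[Si](C)(C)C)[C@@H](CCCCCCC(=O)OC)C(=O)OC(=O)OCC(C)C)O[Si](C)(C)C(C)(C)C | intermediate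
14 | methyl (8R,9R,10E,12S)-12-{[tert-butyl(dimethyl)silyl]oxy}-8-formyl-9-[(trimethylsilyl)ethynyl]heptadec-10-enoate (not isolated) | CCCCC[C@@H](/C=C/[C@@H](C#C[Si](C)(C)C)[C@@H](CCCCCCC(=O)OC)C=O)O[Si](C)(C)C(C)(C)C | intermediate
15 | methyl (8R,9R,10E,12S)-12-{[tert-butyl(dimethyl)silyl]oxy}-8-(hydroxymethyl)-9-[(trimethylsilyl)ethynyl]heptadec-10-enoate | CCCCC[C@@H](/C=C/[C@@H](C#C[Si](C)(C)C)[C@@H](CCCCCCC(=O)OC)CO)O[Si](C)(C)C(C)(C)C | intermediate
16 | (8R,9R,10E,12S)-12-{[tert-butyl(dimethyl)silyl]oxy}-9-ethynyl-8-(hydroxymethyl)heptadec-10-enoic acid | CCCCC[C@@H](/C=C/[C@@H](C#C)[C@@H](CCCCCCC(=O)O)CO)O[Si](C)(C)C(C)(C)C | intermediate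
17 | (8R,9R,10E,12S)-12-{[tert-butyl(dimethyl)silyl]oxy}-9-ethynyl-8-formylheptadec-10-enoic acid | CCCCC[C@@H](/C=C/[C@@H](C#C)[C@@H](CCCCCCC(=O)O)C=O)O[Si](C)(C)C(C)(C)C | intermediate
18 | 7-[(1R,2S)-2-[(1E,3S)-3-{[tert-butyl(dimethyl)silyl]oxy}oct-1-en-1-yl]-5-oxocyclopent-3-en-1-yl]heptanoic acid | CCCCC[C@@H](/C=C/[C@H]1C=CC(=O)[C@@H]1CCCCCCC(=O)O)O[Si](C)(C)C(C)(C)C | intermediate
19 | 7-[(1R,2S)-2-[(1E,3S)-3-hydroxyoct-1-en-1-yl]-5-oxocyclopent-3-en-1-yl]heptanoic acid (PGA1) | CCCCC[C@@H](/C=C/[C@H]1C=CC(=O)[C@@H]1CCCCCCC(=O)O)O | intermediate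
20 | acetic 7-[(1R,2S)-2-[(1E,3S)-3-acetoxyoct-1-en-1-yl]-5-oxocyclopent-3-en-1-yl]heptanoic anhydride (not isolated) | CCCCC[C@@H](/C=C/[C@H]1C=CC(=O)[C@@H]1CCCCCCC(=O)OC(C)=O)OC(C)=O | intermediate
21 | 7-[(1R,2S)-2-[(1E,3S)-3-acetoxyoct-1-en-1-yl]-5-oxocyclopent-3-en-1-yl]heptanoic acid | CCCCC[C@@H](/C=C/[C@H]1C=CC(=O)[C@@H]1CCCCCCC(=O)O)OC(C)=O | target

**Totals**

Total step count: 12. Longest linear sequence: 12 steps (1 to 21); compounds 5 and 8 are purchased.

**Steps most likely to fail**

1. Step 10. The acyl rhodium hydride may partition unproductively: decarbonylation, hydroacylation of the C13=C14 alkene, or oligomerization of the terminal alkyne on the cationic metal instead of ring closure. Fallback, setting out from 17 and returning at 18: semi-hydrogenation of the alkyne over Pd/CaCO3 poisoned with Pb(OAc)2 (Lindlar catalyst, quinoline, H2) would give (8R,9R,10E,12S)-12-{[tert-butyl(dimethyl)silyl]oxy}-9-ethenyl-8-formylheptadec-10-enoic acid F1. Addition of CH2=CHMgBr (2.2 equiv, THF, −78 °C) to the aldehyde would give the dienol (8R,9R,10E,12S)-12-{[tert-butyl(dimethyl)silyl]oxy}-9-ethenyl-8-(1-hydroxyprop-2-en-1-yl)heptadec-10-enoic acid F2 as a mixture of carbinol epimers. Ring-closing metathesis with the second-generation Grubbs catalyst RuCl2(=CHPh)(H2IMes)(PCy3) between the two terminal vinyl groups would form the ring alkene instead of the acyl–alkenyl bond and give 7-{2-[(1E,3S)-3-{[tert-butyl(dimethyl)silyl]oxy}oct-1-en-1-yl]-5-hydroxycyclopent-3-en-1-yl}heptanoic acid with the ring configuration of 18 F3. Dess–Martin oxidation of the allylic alcohol then gives 18.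

2. Step 6. With two ester groups competing for the base, enolization may be incomplete or unselective, leading to condensation or to loss of the ketene acetal geometry that fixes C8. Fallback, setting out from 7 and returning at 12: acylation of 7 with an excess of nonanedioic acid (EDC, DMAP) would give the hydrogen azelate 9-{[(3E,5R,6S)-6-{[tert-butyl(dimethyl)silyl]oxy}-1-(trimethylsilyl)undec-3-en-1-yn-5-yl]oxy}-9-oxononanoic acid F4. With LiN(i-Pr)2 (2.2 equiv, THF, −78 °C) the free carboxyl is held as its lithium carboxylate, so only the allylic ester is enolized. Silylation with Me3SiCl would give the silyl ketene acetal trimethylsilyl ester F5, which rearranges on warming to the bis(trimethylsilyl) ester F6; acidic work-up gives the diacid (2R)-2-[(3R,4E,6S)-6-{[tert-butyl(dimethyl)silyl]oxy}-1-(trimethylsilyl)undec-4-en-1-yn-3-yl]nonanedioic acid F7. Lipase-catalysed esterification (immobilised Candida antarctica lipase B, MeOH, hexane) should take the unhindered terminal carboxyl in preference to the α-branched one and give 12.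

3. Step 3. Facial selectivity in the diynide addition may be insufficient, giving too much of the syn C5 epimer. Fallback, setting out from 6 as the mixture of C5 epimers and returning at 6: Dess–Martin oxidation would converge both epimers on the ynone (6S)-6-{[tert-butyl(dimethyl)silyl]oxy}-1-(trimethylsilyl)undeca-1,3-diyn-5-one F8. Noyori-type asymmetric transfer hydrogenation (RuCl[(S,S)-TsDPEN](p-cymene), i-PrOH, rt; this catalyst enantiomer is chosen by analogy with simple alkynyl ketones) should then set the 5R carbinol under catalyst control.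

**Further compounds**

F1 | step 10 | (8R,9R,10E,12S)-12-{[tert-butyl(dimethyl)silyl]oxy}-9-ethenyl-8-formylheptadec-10-enoic acid | CCCCC[C@@H](/C=C/[C@@H](C=C)[C@@H](CCCCCCC(=O)O)C=O)O[Si](C)(C)C(C)(C)C
F2 | step 10 | (8R,9R,10E,12S)-12-{[tert-butyl(dimethyl)silyl]oxy}-9-ethenyl-8-(1-hydroxyprop-2-en-1-yl)heptadec-10-enoic acid (carbinol epimers) | CCCCC[C@@H](/C=C/[C@@H](C=C)[C@@H](CCCCCCC(=O)O)C(O)C=C)O[Si](C)(C)C(C)(C)C
F3 | step 10 | 7-{2-[(1E,3S)-3-{[tert-butyl(dimethyl)silyl]oxy}oct-1-en-1-yl]-5-hydroxycyclopent-3-en-1-yl}heptanoic acid with the ring configuration of 18 (carbinol epimers) | CCCCC[C@@H](/C=C/[C@H]1C=CC(O)[C@@H]1CCCCCCC(=O)O)O[Si](C)(C)C(C)(C)C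
F4 | step 6 | 9-{[(3E,5R,6S)-6-{[tert-butyl(dimethyl)silyl]oxy}-1-(trimethylsilyl)undec-3-en-1-yn-5-yl]oxy}-9-oxononanoic acid | CCCCC[C@H](O[Si](C)(C)C(C)(C)C)[C@H](OC(=O)CCCCCCCC(=O)O)/C=C/C#C[Si](C)(C)C
F5 | step 6 | silyl ketene acetal trimethylsilyl ester of F4 (not isolated) | CCCCC[C@H](O[Si](C)(C)C(C)(C)C)[C@H](O/C(O[Si](C)(C)C)=C\CCCCCCC(=O)O[Si](C)(C)C)/C=C/C#C[Si](C)(C)C
F6 | step 6 | bis(trimethylsilyl) ester of F7 (not isolated) | CCCCC[C@@H](/C=C/[C@@H](C#C[Si](C)(C)C)[C@@H](CCCCCCC(=O)O[Si](C)(C)C)C(=O)O[Si](C)(C)C)O[Si](C)(C)C(C)(C)C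
F7 | step 6 | (2R)-2-[(3R,4E,6S)-6-{[tert-butyl(dimethyl)silyl]oxy}-1-(trimethylsilyl)undec-4-en-1-yn-3-yl]nonanedioic acid | CCCCC[C@@H](/C=C/[C@@H](C#C[Si](C)(C)C)[C@@H](CCCCCCC(=O)O)C(=O)O)O[Si](C)(C)C(C)(C)C
F8 | step 3 | (6S)-6-{[tert-butyl(dimethyl)silyl]oxy}-1-(trimethylsilyl)undeca-1,3-diyn-5-one | CCCCC[C@H](O[Si](C)(C)C(C)(C)C)C(=O)C#CC#C[Si](C)(C)C
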